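**Retrosynthetic overview**
- Target ⇐ selective diacetylation of the two secondary alcohols of a triol ⇐ MeMgBr on an anti-dihydroxy methyl ketone ⇐ L-proline-catalysed anti-aldol of hydroxyacetone with an (E)-enal (sets both side-chain carbinol centres).
- (E)-Enal ⇐ Weinreb-HWE / DIBAL-H from the ring methyl ketone ⇐ TosMIC nitrile / MeLi from 3-isopropenyl-4-methyl-4-vinylcyclohexanone (ring C–H centre set by equilibration).
- Cyclohexanone ⇐ Wittig methylenation and enol ether hydrolysis of a Diels–Alder adduct.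
- The only ring is formed by a new amine (iminium)-catalysed asymmetric Diels–Alder reaction of (E)-2,4-dimethylpenta-2,4-dienal with a 2-silyloxybutadiene, which sets the quaternary carbon and its neighbour together.
- Dienal ⇐ methacrolein + formyl ylide; diene ⇐ methyl vinyl ketone.

Assumption: catalyst-bound species (iminium ions, enamines) and metal alkoxides of products are not numbered; ylide 2, TosMIC and the Weinreb phosphonate are bought.

**Step 1**
Reactants: 1 methacrolein; 2 2-(triphenylphosphoranylidene)propanal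
Product: 3 (2E)-2,4-dimethylpenta-2,4-dienal
Conditions: toluene, 80 °C (sealed), 16 h
Reagents that add atoms: none
Why: Wittig olefination with a formyl-stabilised ylide, which reacts only at the aldehyde and gives the (E)-trisubstituted enal (CHO trans to the new alkenyl group).

**Step 2**
Reactants: 4 methyl vinyl ketone
Product: 5 tert-butyl(buta-1,3-dien-2-yloxy)dimethylsilane
Conditions: TBSOTf, Et3N, Et2O, 0 °C → rt
Reagents that add atoms: tert-butyldimethylsilyl triflate, CC(C)(C)[Si](C)(C)OS(=O)(=O)C(F)(F)F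
Why: Soft enolisation and O-silylation of the enone, the standard preparation of 2-silyloxybutadienes; no stereocentre is formed.

**Step 3**
Reactants: 3 (2E)-2,4-dimethylpenta-2,4-dienal; 5 tert-butyl(buta-1,3-dien-2-yloxy)dimethylsilane
Product: 6 (1S,6R)-4-[(tert-butyldimethylsilyl)oxy]-1-methyl-6-(prop-1-en-2-yl)cyclohex-3-ene-1-carbaldehyde
Conditions: 9-amino(9-deoxy)epi-quinidine (20 mol%), TFA (40 mol%), 5 (3 equiv), toluene, −20 → 0 °C, 72 h
Reagents that add atoms: none
Why: Proposed new method: primary-amine iminium-catalysed Diels–Alder reaction of an α,β-disubstituted 2,4-dienal with a 2-silyloxydiene; the cinchona primary amine condenses with 3 (secondary amines fail with α-branched enals) to give an iminium ion whose lowered LUMO sits on the α,β-bond, because allylic strain between the 2- and 4-methyl groups twists the isopropenyl group out of conjugation, so the electron-rich diene 5 adds only across C2=C3 with "para" regiochemistry (nucleophilic CH2 of 5 to Cβ); the suprafacial addition carries the E geometry into the product (methyl cis to isopropenyl, formyl trans), and the quinuclidinium/trifluoroacetate ion pair is expected to block one face so that 5 adds to the Cα-Si/Cβ-Re face, setting the quaternary 1S and the 6R centres in one step (the sense is assigned by analogy and must be confirmed; the quinine-derived pseudoenantiomer reverses it); closest known reaction types are the imidazolidinone iminium Diels–Alder of α-unbranched enals, primary-ammonium-salt Diels–Alder reactions of α-substituted acroleins and iminium Mukaiyama–Michael additions of silyl enol ethers.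

**Step 4**
Reactants: 6 (1S,6R)-4-[(tert-butyldimethylsilyl)oxy]-1-methyl-6-(prop-1-en-2-yl)cyclohex-3-ene-1-carbaldehyde
Product: 8 (3R,4R)-4-ethenyl-4-methyl-3-(prop-1-en-2-yl)cyclohexan-1-one, via silyl enol ether triene 7 (not isolated)
Conditions: Ph3PCH3Br, KOtBu, THF, 0 °C → rt; then 1 M HCl, THF, rt
Reagents that add atoms: methyltriphenylphosphonium bromide, C[P+](c1ccccc1)(c1ccccc1)c1ccccc1.[Br-]
Why: Wittig methylenation of a non-enolisable aldehyde on a quaternary carbon, with the silyl enol ether inert to the ylide and then hydrolysed by dilute acid to the ketone; both stereocentres are untouched.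

**Step 5**
Reactants: 8 (3R,4R)-4-ethenyl-4-methyl-3-(prop-1-en-2-yl)cyclohexan-1-one
Product: 9 (3R,4R)-4-ethenyl-4-methyl-3-(prop-1-en-2-yl)cyclohexane-1-carbonitrile (mixture of C1 epimers)
Conditions: TosMIC, KOtBu, DME, EtOH (2 equiv), 0 → 35 °C
Reagents that add atoms: p-toluenesulfonylmethyl isocyanide (TosMIC), Cc1ccc(cc1)S(=O)(=O)C[N+]#[C-]
Why: Van Leusen reductive cyanation turns the unhindered cyclohexanone into the homologous nitrile in one step; the new C1 centre forms as a mixture and is corrected in step 6.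

**Step 6**
Reactants: 9 (3R,4R)-4-ethenyl-4-methyl-3-(prop-1-en-2-yl)cyclohexane-1-carbonitrile
Product: 12 1-[(1S,3R,4R)-4-ethenyl-4-methyl-3-(prop-1-en-2-yl)cyclohexyl]ethan-1-one, via lithium ketimide 10 (not isolated), via epimeric ketone mixture 11 (not isolated)
Conditions: MeLi, Et2O, 0 °C → rt; 2 M HCl, rt; then NaOMe (cat.), MeOH, rt
Reagents that add atoms: methyllithium, C[Li]; water, O
Why: Organolithium addition to the nitrile stops at the ketimide, acid hydrolysis gives the methyl ketone, and methoxide equilibration through the enolate puts the acetyl group equatorial and cis to the isopropenyl group (estimated about 8:1, minor epimer recycled), which sets C1 as S under thermodynamic control.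

**Step 7**
Reactants: 12 1-[(1S,3R,4R)-4-ethenyl-4-methyl-3-(prop-1-en-2-yl)cyclohexyl]ethan-1-one
Product: 13 (2E)-3-[(1S,3R,4R)-4-ethenyl-4-methyl-3-(prop-1-en-2-yl)cyclohexyl]-N-methoxy-N-methylbut-2-enamide
Conditions: (EtO)2P(O)CH2C(O)N(OMe)Me, NaH, THF, 0 → 65 °C
Reagents that add atoms: diethyl {2-[methoxy(methyl)amino]-2-oxoethyl}phosphonate, CCOP(=O)(OCC)CC(=O)N(C)OC
Why: Horner–Wadsworth–Emmons olefination, in which reversible addition to the methyl ketone favours the E-alkene with the amide trans to the bulky cyclohexyl group (estimated about 9:1, separable).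

**Step 8**
Reactants: 13 (2E)-3-[(1S,3R,4R)-4-ethenyl-4-methyl-3-(prop-1-en-2-yl)cyclohexyl]-N-methoxy-N-methylbut-2-enamide
Product: 14 (2E)-3-[(1S,3R,4R)-4-ethenyl-4-methyl-3-(prop-1-en-2-yl)cyclohexyl]but-2-enal
Conditions: DIBAL-H, THF, −78 °C; Rochelle salt
Reagents that add atoms: none
Why: Weinreb amide reduction, where the chelated tetrahedral aluminium adduct survives until work-up so that reduction stops at the aldehyde and the alkene geometry is kept.

**Step 9**
Reactants: 14 (2E)-3-[(1S,3R,4R)-4-ethenyl-4-methyl-3-(prop-1-en-2-yl)cyclohexyl]but-2-enal; 15 hydroxyacetone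
Product: 16 (3S,4S,5E)-6-[(1S,3R,4R)-4-ethenyl-4-methyl-3-(prop-1-en-2-yl)cyclohexyl]-3,4-dihydroxyhept-5-en-2-one
Conditions: L-proline (30 mol%), 15 (10 equiv), DMSO, rt, 48–72 h
Reagents that add atoms: none
Why: List-type proline enamine aldol reaction, in which the (E)-enamine formed at the hydroxylated carbon of hydroxyacetone adds through the acid-organised chair-like (Houk–List) transition state to the re face of the aldehyde, giving the anti-(3S,4S)-diol under catalyst control with the remote ring centres not interfering.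

**Step 10**
Reactants: 16 (3S,4S,5E)-6-[(1S,3R,4R)-4-ethenyl-4-methyl-3-(prop-1-en-2-yl)cyclohexyl]-3,4-dihydroxyhept-5-en-2-one
Product: 17 (3S,4S,5E)-6-[(1S,3R,4R)-4-ethenyl-4-methyl-3-(prop-1-en-2-yl)cyclohexyl]-2-methylhept-5-ene-2,3,4-triol
Conditions: MeMgBr (5 equiv), THF, −78 → 0 °C; H2O/aq. NH4Cl
Reagents that add atoms: methylmagnesium bromide, C[Mg]Br
Why: Grignard addition to the chelated α-alkoxy ketone after deprotonation of both hydroxyls (excess reagent, low temperature against retro-aldol); the new carbinol carbon carries two identical methyl groups, so no stereocentre is formed and C3/C4 are kept.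

**Step 11**
Reactants: 17 (3S,4S,5E)-6-[(1S,3R,4R)-4-ethenyl-4-methyl-3-(prop-1-en-2-yl)cyclohexyl]-2-methylhept-5-ene-2,3,4-triol
Product: 18 (3S,4S,5E)-6-[(1S,3R,4R)-4-ethenyl-4-methyl-3-(prop-1-en-2-yl)cyclohexyl]-2-hydroxy-2-methylhept-5-ene-3,4-diyl diacetate (CNP0119763.1)
Conditions: Ac2O (3 equiv), pyridine, DMAP (5 mol%), CH2Cl2, 0 °C → rt
Reagents that add atoms: acetic anhydride, CC(=O)OC(C)=O
Why: DMAP-catalysed acetylation esterifies the two secondary alcohols while the tertiary carbinol is too hindered to react under these mild conditions.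

**Compound list**
1 | methacrolein | CC(=C)C=O | starting material
2 | 2-(triphenylphosphoranylidene)propanal | CC(C=O)=P(c1ccccc1)(c1ccccc1)c1ccccc1 | starting material
3 | (2E)-2,4-dimethylpenta-2,4-dienal | O=C/C(C)=C/C(C)=C | intermediate
4 | methyl vinyl ketone | CC(=O)C=C | starting material
5 | tert-butyl(buta-1,3-dien-2-yloxy)dimethylsilane | C=CC(=C)O[Si](C)(C)C(C)(C)C | intermediate
6 | (1S,6R)-4-[(tert-butyldimethylsilyl)oxy]-1-methyl-6-(prop-1-en-2-yl)cyclohex-3-ene-1-carbaldehyde | O=C[C@@]1(C)CC=C(O[Si](C)(C)C(C)(C)C)C[C@@H]1C(=C)C | intermediate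
7 | tert-butyl{[(4R,5R)-4-ethenyl-4-methyl-5-(prop-1-en-2-yl)cyclohex-1-en-1-yl]oxy}dimethylsilane (not isolated) | C=C[C@@]1(C)CC=C(O[Si](C)(C)C(C)(C)C)C[C@@H]1C(=C)C | intermediate
8 | (3R,4R)-4-ethenyl-4-methyl-3-(prop-1-en-2-yl)cyclohexan-1-one | C=C[C@@]1(C)CCC(=O)C[C@@H]1C(=C)C | intermediate
9 | (3R,4R)-4-ethenyl-4-methyl-3-(prop-1-en-2-yl)cyclohexane-1-carbonitrile (C1 epimers) | C=C[C@@]1(C)CCC(C#N)C[C@@H]1C(=C)C | intermediate
10 | lithium {1-[(3R,4R)-4-ethenyl-4-methyl-3-(prop-1-en-2-yl)cyclohexyl]ethylidene}azanide (not isolated) | C=C[C@@]1(C)CCC(C(C)=N[Li])C[C@@H]1C(=C)C | intermediate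
11 | 1-[(3R,4R)-4-ethenyl-4-methyl-3-(prop-1-en-2-yl)cyclohexyl]ethan-1-one, C1 epimer mixture (not isolated) | C=C[C@@]1(C)CCC(C(C)=O)C[C@@H]1C(=C)C | intermediate
12 | 1-[(1S,3R,4R)-4-ethenyl-4-methyl-3-(prop-1-en-2-yl)cyclohexyl]ethan-1-one | C=C[C@@]1(C)CC[C@H](C(C)=O)C[C@@H]1C(=C)C | intermediate
13 | (2E)-3-[(1S,3R,4R)-4-ethenyl-4-methyl-3-(prop-1-en-2-yl)cyclohexyl]-N-methoxy-N-methylbut-2-enamide | C=C[C@@]1(C)CC[C@H](/C(C)=C/C(=O)N(C)OC)C[C@@H]1C(=C)C | intermediate
14 | (2E)-3-[(1S,3R,4R)-4-ethenyl-4-methyl-3-(prop-1-en-2-yl)cyclohexyl]but-2-enal | C=C[C@@]1(C)CC[C@H](/C(C)=C/C=O)C[C@@H]1C(=C)C | intermediate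
15 | hydroxyacetone (1-hydroxypropan-2-one) | CC(=O)CO | starting material
16 | (3S,4S,5E)-6-[(1S,3R,4R)-4-ethenyl-4-methyl-3-(prop-1-en-2-yl)cyclohexyl]-3,4-dihydroxyhept-5-en-2-one | C=C[C@@]1(C)CC[C@H](/C(C)=C/[C@H](O)[C@H](O)C(C)=O)C[C@@H]1C(=C)C | intermediate
17 | (3S,4S,5E)-6-[(1S,3R,4R)-4-ethenyl-4-methyl-3-(prop-1-en-2-yl)cyclohexyl]-2-methylhept-5-ene-2,3,4-triol | C=C[C@@]1(C)CC[C@H](/C(C)=C/[C@H](O)[C@H](O)C(C)(C)O)C[C@@H]1C(=C)C | intermediate
18 | (3S,4S,5E)-6-[(1S,3R,4R)-4-ethenyl-4-methyl-3-(prop-1-en-2-yl)cyclohexyl]-2-hydroxy-2-methylhept-5-ene-3,4-diyl diacetate | C=C[C@@]1(C)CC[C@H](/C(C)=C/[C@H](OC(C)=O)[C@H](OC(C)=O)C(C)(C)O)C[C@@H]1C(=C)C | target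

**Step count**
Total: 11 steps. Longest linear sequence: 10 steps (1, 3–11); step 2 is a one-step side branch.

**Three steps most likely to fail**

Step 3 (the proposed new reaction). The dienophile is a hindered trisubstituted enal. Mannich-type attack of 5 on the iminium carbon, protodesilylation of 5 or 6, low ee or the wrong facial sense are all conceivable. The fallback uses known chemistry, sets out from 3 and 5 and comes back at 6. It replaces covalent aminocatalysis by Lewis-acid activation of the free aldehyde with the triflimide-activated oxazaborolidinium salt made from α,α-diphenylprolinol and o-tolylboroxine (10–20 mol%, CH2Cl2, −78 → −40 °C). This catalyst class has precedent for Diels–Alder reactions of α-substituted and α,β-disubstituted enals and of 2-silyloxybutadienes. The cycloaddition is concerted, so the E geometry is again transferred, and the catalyst antipode is taken that exposes the Cα-Si/Cβ-Re face. No new compound is made.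

Step 7. HWE reactions of an enolisable, α-branched methyl ketone with the rather unreactive Weinreb phosphonate can stall or give a poor E/Z ratio. The fallback sets out from 12 and comes back at 14, building the trisubstituted alkene by syn-carbometalation of an alkyne instead of carbonyl olefination. Kinetic enolisation of 12 (LDA, THF, −78 °C) and trapping with ClP(O)(OEt)2 gives the enol phosphate F1 (not isolated), which excess LDA eliminates to the terminal alkyne F2. Zirconium-catalysed methylalumination (Me3Al, Cp2ZrCl2 cat., CH2Cl2, rt) gives only the (E)-alkenylalane F3 (not isolated). Its n-BuLi ate complex is hydroxymethylated with paraformaldehyde to the (E)-allylic alcohol F4, and MnO2 in CH2Cl2 oxidises this to 14.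

Step 9. The acceptor is an sp2-bound, β,β-disubstituted enal. A lower anti/syn ratio than with α-branched alkyl aldehydes, slow conversion and proline-mediated E/Z scrambling of 14 through its iminium/dienamine are the risks. The fallback sets out from 14 and comes back at 17, using a chiral tin(II) Lewis-acid Mukaiyama aldol instead of enamine catalysis. The glycolate ketene silyl thioacetal F5 (from S-ethyl (benzyloxy)thioacetate, LDA, TMSCl) is added to 14 with Sn(OTf)2, a proline-derived N-(1-naphthyl)aminomethylpyrrolidine diamine and Bu2Sn(OAc)2 in CH2Cl2 at −78 °C. This system is anti-selective with the benzyloxy donor and accepts enals; the diamine antipode is chosen for the 2S,3S product, the anti aldol thioester F6. Excess MeMgBr converts the thioester into the tertiary carbinol benzyl ether F7, and LiDBB (THF, −78 °C) removes the benzyl group without touching the alkenes to give 17.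

**Further compounds**
F0 | step 3 | none | none
F1 | step 7 | diethyl 1-[(1S,3R,4R)-4-ethenyl-4-methyl-3-(prop-1-en-2-yl)cyclohexyl]ethenyl phosphate | C=C[C@@]1(C)CC[C@H](C(=C)OP(=O)(OCC)OCC)C[C@@H]1C(=C)C
F2 | step 7 | (1R,2R,4S)-1-ethenyl-4-ethynyl-1-methyl-2-(prop-1-en-2-yl)cyclohexane | C=C[C@@]1(C)CC[C@H](C#C)C[C@@H]1C(=C)C
F3 | step 7 | dimethyl{(1E)-2-[(1S,3R,4R)-4-ethenyl-4-methyl-3-(prop-1-en-2-yl)cyclohexyl]prop-1-en-1-yl}alumane | C=C[C@@]1(C)CC[C@H](/C(C)=C/[Al](C)C)C[C@@H]1C(=C)C
F4 | step 7 | (2E)-3-[(1S,3R,4R)-4-ethenyl-4-methyl-3-(prop-1-en-2-yl)cyclohexyl]but-2-en-1-ol | C=C[C@@]1(C)CC[C@H](/C(C)=C/CO)C[C@@H]1C(=C)C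
F5 | step 9 | (Z)-{[2-(benzyloxy)-1-(ethylsulfanyl)ethenyl]oxy}trimethylsilane | CCS/C(O[Si](C)(C)C)=C\OCc1ccccc1
F6 | step 9 | S-ethyl (2S,3S,4E)-2-(benzyloxy)-5-[(1S,3R,4R)-4-ethenyl-4-methyl-3-(prop-1-en-2-yl)cyclohexyl]-3-hydroxyhex-4-enethioate | C=C[C@@]1(C)CC[C@H](/C(C)=C/[C@H](O)[C@H](OCc2ccccc2)C(=O)SCC)C[C@@H]1C(=C)C
F7 | step 9 | (3S,4S,5E)-3-(benzyloxy)-6-[(1S,3R,4R)-4-ethenyl-4-methyl-3-(prop-1-en-2-yl)cyclohexyl]-2-methylhept-5-ene-2,4-diol | C=C[C@@]1(C)CC[C@H](/C(C)=C/[C@H](O)[C@H](OCc2ccccc2)C(C)(C)O)C[C@@H]1C(=C)C
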